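Ring was what you wanted a quick number for, and your hunch was that this flask would be finished well before the asked time.

- epsilon: solid substrate 1.6 M; the very flask that is asked about, followed so far
- flask: solid substrate 1.6 M; time 4.0 h

epsilon run (percent of the solid substrate charged)

| time / min | solid substrate / % | ring / % |
|---|---|---|
| 6.00 | 86 | 6 |
| 20.0 | 52 | 36 |
| 30.0 | 35 | 62 |
| 50.0 | 1 | 98 |
| 80.0 | 0 | 102 |
| 90.0 | 1 | 101 |
| 120 | 0 | 104 |

(readings scatter by 2 percentage points)

- solid, in amounts per volume of the solution: solid substrate
- at the start none of the solid substrate is in solution
- what has only dissolved of solid substrate counts as not reacted
- the reaction counts as stopped when no species that holds the solid substrate changes by six tenths of a point or more over the second half of the time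

* the state of affairs at 4.0 h: stopped, and by what, or still going (for what has run out or reacted, a solid counts together with what of it has only dissolved) (forward and back rates have come level / it is still moving / all of the solid substrate has reacted)
* part of the solid substrate that has turned into other species by 4.0 h (what has only dissolved does not count)
* amount of ring at 4.0 h, in percent of the solid substrate charged

I asked first what the end must be. From 80.0 min on, the readings of this flask held solid substrate at 0% to 1% and ring at 101% to 104%, each good to 2 percentage points, so I saw nothing returning and took the end to be ring at about the charge. Then I asked how fast that end is approached. The solid substrate fell in a nearly straight line, which I read as a solution fed by dissolving solid. Between 6.00 min and 30.0 min the readings gave 0.0340 M min⁻¹, and I carried this feed, the fall of c(solid substrate) per minute while solid is left. The charge divided by the feed gave an emptying time of 47.1 min, and the asked 240 min is longer than that, so I expected no solid substrate at the asked time.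

My forecast read: all of the solid substrate has reacted, conversion 100%, ring 100%, since “the rate stays constant while solid remains”. This flask gave all of the solid substrate has reacted, conversion 100% and ring 100%.

    starting material → ring (k = 0.00494 s⁻¹)
    2 starting material ⇌ open dimer (K = 0.593 M⁻¹, k = 0.00174 M⁻¹ s⁻¹)
    solid substrate ⇌ starting material, rate k3*(cs3 - [starting material]) while solid is left; crystals form when [starting material] > cs3 (solubility = 0.330 M, k = 0.00260 s⁻¹)

At 0.437 h in this flask, starting material had a half-life of 2.3 min by its step to ring, shorter than the 47.1 min that the feed gives for emptying, and it was made 1.00 times as fast as it was used. Dissolving reached the midpoint of its turnover by 0.374 h, and the step to ring by 0.437 h. For a second flask with 0.64 M of solid substrate, the feed gives 18.8 min, shorter than 240 min, and that flask stood at 100% ring with 0% of its solid substrate left.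

The data are calculated with constants of no real substance, noise included.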